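The target is numbered as a 1-benzofuran-2-one. Its C4 ester oxygen, its C3a–C3 bond and its C7a lactone oxygen are all cis on the cyclohexene ring, and the exocyclic methylene carbon lies 1,3 to the C4 oxygen. That carbon is therefore tied to the C4 oxygen as a temporary tetrahydrofuran. The iodomalonate ether of a (1R)-cyclohexa-2,5-dienol (from diethyl methylenemalonate) undergoes iodine-atom-transfer 5-exo cyclization and lactonization. This forms C3–C3a and O1–C7a in one operation and relays both new ring stereocentres from one CBS-set carbinol. Dealkoxycarbonylation and base-induced β-elimination then reopen the ether, freeing the methylene group and the C4 alkoxide for acylation. (S)-Citronellal supplies the side-chain stereocentre.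

Key step: step 10

Remark on the chemistry: ring positions are cited with the 1-benzofuran-2(3H)-one numbering of the target (O1, C2, C3, C3a, C4, C5, C6, C7, C7a), also for earlier intermediates ("future C3a"); (R)-2-methylbutanoic acid and stabilized diethyl methylenemalonate are taken as purchasable; TBDPS = tert-butyl(diphenyl)silyl.

Step 1
Reactants: 1 (S)-citronellal; 2 2-(3-chloropropyl)-2-methyl-1,3-dioxolane
Product: 4 (6S)-6,10-dimethyl-1-(2-methyl-1,3-dioxolan-2-yl)undec-9-en-4-ol (both C4 epimers), via Grignard reagent 3 (not isolated)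
Conditions: 2, Mg, THF, reflux; then 1, 0 °C; aq. NH4Cl
Reagents that add atoms: none
Why: Grignard addition of the alkylmagnesium chloride made from 2 to the aldehyde should give the secondary alcohol, whose new carbinol centre is left uncontrolled because step 2 oxidises it, while the (S)-methyl centre bought with citronellal is not touched.

Step 2
Reactants: 4 (6S)-6,10-dimethyl-1-(2-methyl-1,3-dioxolan-2-yl)undec-9-en-4-ol
Product: 5 (6S)-6,10-dimethyl-1-(2-methyl-1,3-dioxolan-2-yl)undec-9-en-4-one
Conditions: Dess–Martin periodinane, NaHCO3, CH2Cl2, rt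
Reagents that add atoms: none
Why: Dess–Martin oxidation should convert the secondary alcohol into the ketone under buffered neutral conditions that leave the trisubstituted alkene and the dioxolane intact and erase the uncontrolled carbinol centre.

Step 3
Reactants: 5 (6S)-6,10-dimethyl-1-(2-methyl-1,3-dioxolan-2-yl)undec-9-en-4-one
Product: 7 3-methyl-2-[(2S)-6-methylhept-5-en-2-yl]cyclohex-2-en-1-one, via diketone 6 (not isolated)
Conditions: 2 M HCl, THF, rt; then KOH, MeOH, 65 °C
Reagents that add atoms: none
Why: Acid hydrolysis of the dioxolane frees the 2,6-diketone and hydroxide then effects the intramolecular aldol condensation in which the C7 methylene attacks the methyl ketone, the reversible aldol step funnelling material to the conjugated tetrasubstituted 2-alkyl-3-methylcyclohexenone, while the side-chain stereocentre, β to the ketone, cannot enolise.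

Step 4
Reactants: 7 3-methyl-2-[(2S)-6-methylhept-5-en-2-yl]cyclohex-2-en-1-one
Product: 10 2-[(2S)-5-hydroxypentan-2-yl]-3-methylcyclohex-2-en-1-one, via ozonide 8 (not isolated), via aldehyde 9 (not isolated)
Conditions: O3, CH2Cl2, −78 °C (Sudan red 7B end point); PPh3; then NaBH(OAc)3, AcOH, rt
Reagents that add atoms: ozone, [O-][O+]=O
Why: Ozone should cleave the electron-rich trisubstituted alkene much faster than the electron-poor enone double bond, PPh3 reduces the ozonide to the aldehyde, and NaBH(OAc)3 reduces aldehydes but not the hindered enone carbonyl (chemoselective ozonolysis and hydride reduction).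

Step 5
Reactants: 10 2-[(2S)-5-hydroxypentan-2-yl]-3-methylcyclohex-2-en-1-one
Product: 11 2-[(2S)-5-{[tert-butyl(diphenyl)silyl]oxy}pentan-2-yl]-3-methylcyclohex-2-en-1-one
Conditions: TBDPSCl, imidazole, DMF, rt
Reagents that add atoms: tert-butyl(chloro)diphenylsilane, CC(C)(C)[Si](Cl)(c1ccccc1)c1ccccc1
Why: Imidazole-promoted silylation protects the only hydroxyl as a robust TBDPS ether that should survive the bases, radicals and hot chloride of the later steps.

Step 6
Reactants: 11 2-[(2S)-5-{[tert-butyl(diphenyl)silyl]oxy}pentan-2-yl]-3-methylcyclohex-2-en-1-one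
Product: 13 3-methyl-6-(phenylselanyl)-2-[(2S)-5-{[tert-butyl(diphenyl)silyl]oxy}pentan-2-yl]cyclohex-2-en-1-one (both C6 epimers), via lithium dienolate 12 (not isolated)
Conditions: LiN(iPr)2, THF, −78 °C; PhSeBr, −78 °C
Reagents that add atoms: benzeneselenenyl bromide, Br[Se]c1ccccc1
Why: Kinetic deprotonation at low temperature takes the α′ proton (future C3a) to give the cross-conjugated enolate, which is selenenylated by PhSeBr; the new C–Se centre forms as both epimers, which does not matter because it is destroyed in step 8.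

Step 7
Reactants: 13 3-methyl-6-(phenylselanyl)-2-[(2S)-5-{[tert-butyl(diphenyl)silyl]oxy}pentan-2-yl]cyclohex-2-en-1-one
Product: 14 (1S)-3-methyl-6-(phenylselanyl)-2-[(2S)-5-{[tert-butyl(diphenyl)silyl]oxy}pentan-2-yl]cyclohex-2-en-1-ol (both C6 epimers)
Conditions: (S)-1-methyl-3,3-diphenyltetrahydro-1H,3H-pyrrolo[1,2-c][1,3,2]oxazaborole (20 mol%), BH3·SMe2, THF, −40 °C; MeOH
Reagents that add atoms: none
Why: CBS reduction, in which the oxazaborolidine-bound borane delivers hydride to the carbonyl face fixed by the (S)-catalyst with the substituted alkenyl side as the large group, should set the carbinol centre (future C4; (1S) here, (1R) in 16 by a change of priorities only) under reagent control for both selenide epimers and without conjugate reduction.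

Step 8
Reactants: 14 (1S)-3-methyl-6-(phenylselanyl)-2-[(2S)-5-{[tert-butyl(diphenyl)silyl]oxy}pentan-2-yl]cyclohex-2-en-1-ol
Product: 16 (1R)-2-[(2S)-5-{[tert-butyl(diphenyl)silyl]oxy}pentan-2-yl]-3-methylcyclohexa-2,5-dien-1-ol, via selenoxide 15 (not isolated)
Conditions: 30% H2O2, pyridine, CH2Cl2, 0 °C to rt; base-washed glassware, used at once
Reagents that add atoms: none
Why: Oxidation to the selenoxide and spontaneous syn-elimination, which in β-hydroxy selenoxides runs away from the carbinol carbon, should place the new double bond between the future C3a and C7a and give the doubly allylic alcohol with its carbinol configuration unchanged.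

Step 9
Reactants: 16 (1R)-2-[(2S)-5-{[tert-butyl(diphenyl)silyl]oxy}pentan-2-yl]-3-methylcyclohexa-2,5-dien-1-ol; 17 diethyl methylenemalonate
Product: 20 diethyl 2-iodo-2-({[(1R)-2-[(2S)-5-{[tert-butyl(diphenyl)silyl]oxy}pentan-2-yl]-3-methylcyclohexa-2,5-dien-1-yl]oxy}methyl)propanedioate, via sodium alkoxide 18 (not isolated), via sodium malonate enolate 19 (not isolated)
Conditions: NaN(SiMe3)2, THF, −78 °C; 17 (slow addition); then N-iodosuccinimide, −78 °C, dark
Reagents that add atoms: N-iodosuccinimide, O=C1CCC(=O)N1I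
Why: Oxa-Michael addition of the sodium alkoxide to the very electrophilic methylenemalonate gives the stabilised malonate enolate directly, which N-iodosuccinimide iodinates at carbon; the C–O bond of the carbinol is not involved, so its configuration is retained.

Step 10
Reactants: 20 diethyl 2-iodo-2-({[(1R)-2-[(2S)-5-{[tert-butyl(diphenyl)silyl]oxy}pentan-2-yl]-3-methylcyclohexa-2,5-dien-1-yl]oxy}methyl)propanedioate
Product: 22 tricyclic ester lactone (target 1-benzofuran-2-one skeleton with quaternary C3 bearing CO2Et and a CH2 group bonded to the C4 oxygen; 3a-H, 4-H and 7a-H all cis; side chain as TBDPS ether), via iodo diester 21 (not isolated)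
Conditions: (Bu3Sn)2 (10 mol%), hν (sunlamp), benzene, 25 °C; then 80 °C
Reagents that add atoms: none
Why: Homolysis of the tertiary C–I bond gives an electrophilic malonyl radical that adds 5-exo-trig to the proximal carbon (future C3a) of the disubstituted ring alkene, the secondary radical at the future C7a takes iodine from 20 to carry the chain, and on heating the syn ester carbonyl oxygen displaces that iodide with loss of iodoethane, so that C3–C3a and O1–C7a form in one operation. The closest known reaction type is the Kharasch-type iodine-atom-transfer cyclization of iodomalonates followed by thermal lactonization of the γ-iodo ester. The tetrahydrofuran closes by 5-exo-trig radical attack and the γ-lactone by 5-exo-tet substitution. C3a is fixed by the three-atom tether from the C4 oxygen, which can only reach the alkene face syn to that oxygen; iodine is delivered to C7a on the open face anti to the new C3–C3a bond and is then inverted by the intramolecular substitution, which places O1 cis to C3; the quaternary C3 is dictated by the two cis ring fusions. The step needs attack on the disubstituted alkene and not on the tetrasubstituted one that is also allylic to the ether oxygen (secured by the much slower 5-exo addition to a fully substituted carbon carrying the branched chain), 5-exo over 6-endo closure (the bridged product is strained), and lactonization over loss of HI (secured by the geminal ester pair, one ester always being syn to the iodide, and by neutral conditions).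

Step 11
Reactants: 22 tricyclic ester lactone
Product: 23 tricyclic lactone (as 22 but with H at C3; O–CH2–C3 tetrahydrofuran and γ-lactone both cis-fused)
Conditions: LiCl, H2O, DMSO, 140 °C
Reagents that add atoms: none
Why: Krapcho dealkoxycarbonylation should remove the exo ester (chloride dealkylates the ethyl ester, the β-carbonyl carboxylate loses CO2) and water protonates the lactone enolate on its open face, the only face that keeps both five-membered rings cis-fused at C3.

Step 12
Reactants: 23 tricyclic lactone; 24 (R)-2-methylbutanoic acid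
Product: 28 (3aR,4R,7aR)-5-[(2S)-5-{[tert-butyl(diphenyl)silyl]oxy}pentan-2-yl]-6-methyl-3-methylidene-2-oxo-2,3,3a,4,7,7a-hexahydro-1-benzofuran-4-yl (2R)-2-methylbutanoate, via lithium enolate 25 (not isolated), via lithium alkoxide 26 (not isolated), via mixed anhydride 27 (not isolated)
Conditions: LiN(iPr)2, THF, −78 to 0 °C; then 27 (from 24, 2,4,6-trichlorobenzoyl chloride, Et3N, THF), −78 to 0 °C
Reagents that add atoms: none
Why: Kinetic deprotonation at C3 gives the lactone enolate, which on warming expels the β-alkoxide (E1cB opening of the tetrahydrofuran, as in the base-induced opening of 7-oxanorbornane esters; the reverse is a disfavoured 5-endo-trig addition, so the ring does not re-close), and the freed C4 alkoxide is acylated by the Yamaguchi-type mixed anhydride at its less hindered aliphatic carbonyl with retention at C4 and at the acid's α-centre.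

Step 13
Reactants: 28 silyl-protected target
Product: 29 (3aR,4R,7aR)-5-[(2S)-5-hydroxypentan-2-yl]-6-methyl-3-methylidene-2-oxo-2,3,3a,4,7,7a-hexahydro-1-benzofuran-4-yl (2R)-2-methylbutanoate
Conditions: HF·pyridine, pyridine, THF, 0 °C to rt
Reagents that add atoms: none
Why: Fluoride-mediated cleavage of the primary silyl ether under buffered conditions should leave the allylic ester and the methylene lactone intact.

Compound list
1 | (S)-citronellal, (3S)-3,7-dimethyloct-6-enal | O=CC[C@@H](C)CCC=C(C)C | starting material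
2 | 2-(3-chloropropyl)-2-methyl-1,3-dioxolane | CC1(CCCCl)OCCO1 | starting material
3 | [3-(2-methyl-1,3-dioxolan-2-yl)propyl]magnesium chloride | CC1(CCC[Mg]Cl)OCCO1 | intermediate (not isolated)
4 | (6S)-6,10-dimethyl-1-(2-methyl-1,3-dioxolan-2-yl)undec-9-en-4-ol, C4 epimers | CC1(CCCC(O)C[C@@H](C)CCC=C(C)C)OCCO1 | intermediate
5 | (6S)-6,10-dimethyl-1-(2-methyl-1,3-dioxolan-2-yl)undec-9-en-4-one | CC1(CCCC(=O)C[C@@H](C)CCC=C(C)C)OCCO1 | intermediate
6 | (8S)-8,12-dimethyltridec-11-ene-2,6-dione | CC(=O)CCCC(=O)C[C@@H](C)CCC=C(C)C | intermediate (not isolated)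
7 | 3-methyl-2-[(2S)-6-methylhept-5-en-2-yl]cyclohex-2-en-1-one | CC1=C([C@@H](C)CCC=C(C)C)C(=O)CCC1 | intermediate
8 | 2-[(2S)-4-(5,5-dimethyl-1,2,4-trioxolan-3-yl)butan-2-yl]-3-methylcyclohex-2-en-1-one (ozonide) | CC1=C([C@@H](C)CCC2OOC(C)(C)O2)C(=O)CCC1 | intermediate (not isolated)
9 | (4S)-4-(2-methyl-6-oxocyclohex-1-en-1-yl)pentanal | CC1=C([C@@H](C)CCC=O)C(=O)CCC1 | intermediate (not isolated)
10 | 2-[(2S)-5-hydroxypentan-2-yl]-3-methylcyclohex-2-en-1-one | CC1=C([C@@H](C)CCCO)C(=O)CCC1 | intermediate
11 | 2-[(2S)-5-{[tert-butyl(diphenyl)silyl]oxy}pentan-2-yl]-3-methylcyclohex-2-en-1-one | CC1=C([C@@H](C)CCCO[Si](c2ccccc2)(c2ccccc2)C(C)(C)C)C(=O)CCC1 | intermediate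
12 | lithium 5-methyl-6-[(2S)-5-{[tert-butyl(diphenyl)silyl]oxy}pentan-2-yl]cyclohexa-1,5-dien-1-olate | [Li+].[O-]C1=CCCC(C)=C1[C@@H](C)CCCO[Si](c1ccccc1)(c1ccccc1)C(C)(C)C | intermediate (not isolated)
13 | 3-methyl-6-(phenylselanyl)-2-[(2S)-5-{[tert-butyl(diphenyl)silyl]oxy}pentan-2-yl]cyclohex-2-en-1-one, C6 epimers | CC1=C([C@@H](C)CCCO[Si](c2ccccc2)(c2ccccc2)C(C)(C)C)C(=O)C([Se]c2ccccc2)CC1 | intermediate
14 | (1S)-3-methyl-6-(phenylselanyl)-2-[(2S)-5-{[tert-butyl(diphenyl)silyl]oxy}pentan-2-yl]cyclohex-2-en-1-ol, C6 epimers | CC1=C([C@@H](C)CCCO[Si](c2ccccc2)(c2ccccc2)C(C)(C)C)[C@H](O)C([Se]c2ccccc2)CC1 | intermediate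
15 | selenoxide of 14 | CC1=C([C@@H](C)CCCO[Si](c2ccccc2)(c2ccccc2)C(C)(C)C)[C@H](O)C([Se](=O)c2ccccc2)CC1 | intermediate (not isolated)
16 | (1R)-2-[(2S)-5-{[tert-butyl(diphenyl)silyl]oxy}pentan-2-yl]-3-methylcyclohexa-2,5-dien-1-ol | CC1=C([C@@H](C)CCCO[Si](c2ccccc2)(c2ccccc2)C(C)(C)C)[C@H](O)C=CC1 | intermediate
17 | diethyl methylenemalonate (diethyl 2-methylidenepropanedioate) | C=C(C(=O)OCC)C(=O)OCC | starting material
18 | sodium alkoxide of 16 | CC1=C([C@@H](C)CCCO[Si](c2ccccc2)(c2ccccc2)C(C)(C)C)[C@H]([O-])C=CC1.[Na+] | intermediate (not isolated)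
19 | sodium enolate of diethyl 2-({[(1R)-dienyl]oxy}methyl)propanedioate | CC1=C([C@@H](C)CCCO[Si](c2ccccc2)(c2ccccc2)C(C)(C)C)[C@H](OCC(C(=O)OCC)=C([O-])OCC)C=CC1.[Na+] | intermediate (not isolated)
20 | diethyl 2-iodo-2-({[(1R)-2-[(2S)-5-{[tert-butyl(diphenyl)silyl]oxy}pentan-2-yl]-3-methylcyclohexa-2,5-dien-1-yl]oxy}methyl)propanedioate | CC1=C([C@@H](C)CCCO[Si](c2ccccc2)(c2ccccc2)C(C)(C)C)[C@H](OCC(I)(C(=O)OCC)C(=O)OCC)C=CC1 | intermediate
21 | diethyl 4-iodo-6-methyl-7-[(2S)-5-{[tert-butyl(diphenyl)silyl]oxy}pentan-2-yl]-3a,4,5,7a-tetrahydro-1-benzofuran-3,3(2H)-dicarboxylate, cis ring fusion, iodine trans to C3 | CCOC(=O)C1(C(=O)OCC)CO[C@H]2C([C@@H](C)CCCO[Si](c3ccccc3)(c3ccccc3)C(C)(C)C)=C(C)C[C@H](I)[C@@H]12 | intermediate (not isolated)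
22 | tricyclic ester lactone: target lactone skeleton, C3 quaternary with CO2Et and a CH2–O bridge to C4, all ring fusions cis, TBDPS ether | O=C1O[C@@H]2CC(C)=C([C@@H](C)CCCO[Si](c4ccccc4)(c4ccccc4)C(C)(C)C)[C@@H]3OC[C@@]1(C(=O)OCC)[C@H]23 | intermediate
23 | tricyclic lactone: as 22 with H at C3 | O=C1O[C@@H]2CC(C)=C([C@@H](C)CCCO[Si](c4ccccc4)(c4ccccc4)C(C)(C)C)[C@@H]3OC[C@H]1[C@H]23 | intermediate
24 | (R)-2-methylbutanoic acid | CC[C@@H](C)C(=O)O | starting material
25 | lithium enolate of 23 | [Li+].[O-]C1=C2CO[C@H]3C([C@@H](C)CCCO[Si](c4ccccc4)(c4ccccc4)C(C)(C)C)=C(C)C[C@@H](O1)[C@@H]23 | intermediate (not isolated)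
26 | lithium (3aS,4R,7aR)-5-[(2S)-5-{[tert-butyl(diphenyl)silyl]oxy}pentan-2-yl]-6-methyl-3-methylidene-2-oxo-2,3,3a,4,7,7a-hexahydro-1-benzofuran-4-olate | C=C1C(=O)O[C@@H]2CC(C)=C([C@@H](C)CCCO[Si](c3ccccc3)(c3ccccc3)C(C)(C)C)[C@H]([O-])[C@H]12.[Li+] | intermediate (not isolated)
27 | (2R)-2-methylbutanoic 2,4,6-trichlorobenzoic anhydride | CC[C@@H](C)C(=O)OC(=O)c1c(Cl)cc(Cl)cc1Cl | intermediate (not isolated)
28 | (3aR,4R,7aR)-5-[(2S)-5-{[tert-butyl(diphenyl)silyl]oxy}pentan-2-yl]-6-methyl-3-methylidene-2-oxo-2,3,3a,4,7,7a-hexahydro-1-benzofuran-4-yl (2R)-2-methylbutanoate | C=C1C(=O)O[C@@H]2CC(C)=C([C@@H](C)CCCO[Si](c3ccccc3)(c3ccccc3)C(C)(C)C)[C@H](OC(=O)[C@H](C)CC)[C@H]12 | intermediate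
29 | (3aR,4R,7aR)-5-[(2S)-5-hydroxypentan-2-yl]-6-methyl-3-methylidene-2-oxo-2,3,3a,4,7,7a-hexahydro-1-benzofuran-4-yl (2R)-2-methylbutanoate | C=C1C(=O)O[C@@H]2CC(C)=C([C@@H](C)CCCO)[C@H](OC(=O)[C@H](C)CC)[C@H]12 | target

Total step count: 13. Longest linear sequence: 13 steps (1 to 29).

Steps most likely to fail

Step 10 (key step). The chain may break down through hydrogen-atom abstraction from the doubly allylic ring CH2 with aromatization of the dienyl ether, or HI may be lost from the secondary iodide before lactonization. The fallback is an oxidative radical–polar crossover without a halide. Setting out from 16, conjugate addition to 17 with only catalytic NaN(SiMe3)2 and a proton quench should give diethyl 2-({[(1R)-2-[(2S)-5-{[tert-butyl(diphenyl)silyl]oxy}pentan-2-yl]-3-methylcyclohexa-2,5-dien-1-yl]oxy}methyl)propanedioate F1. Mn(OAc)3·2H2O (2 equiv) and Cu(OTf)2 in MeCN then generate the malonyl radical from the C–H bond with trivalent manganese, and divalent copper oxidises the cyclized radical so that the syn ester closes the lactone directly. This comes back to the route at 22.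

Step 12. The β-elimination may be slow because the ring opening is the reverse of a 5-endo-trig addition, and the freed methylene lactone may be oligomerized by the alkoxide before acylation. The fallback masks the methylene group, acylates, and unmasks. Setting out from 23, the enolate is formed and warmed as before but quenched with PhSH, so that thiolate adds to the methylene lactone as soon as it forms and the 3-[(phenylsulfanyl)methyl] lactone alcohol F2 is isolated. Esterification with 24 (EDC, DMAP, CH2Cl2) gives the 3-[(phenylsulfanyl)methyl] lactone (2R)-2-methylbutanoate F3. NaIO4 gives the sulfoxide F4, and thermal syn-elimination (toluene, CaCO3, 110 °C) restores the methylene group. This comes back to the route at 28.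

Step 7. Reagent control may erode (poor facial selectivity) because the α′-selanyl group makes the two sides of the ketone similar in size. The fallback is a sulfoxide-directed reduction with sulfur as the controlling stereocentre. Setting out from 11, the kinetic enolate (LiN(iPr)2) is sulfinylated with (1R,2S,5R)-menthyl (S)-4-methylbenzenesulfinate to give the (R)-sulfinyl ketone, 3-methyl-6-[(R)-(4-methylphenyl)sulfinyl]-2-[(2S)-5-{[tert-butyl(diphenyl)silyl]oxy}pentan-2-yl]cyclohex-2-en-1-one F5. Reduction with iBu2AlH (THF, −78 °C) under control of the sulfoxide gives the (1S)-hydroxy sulfoxide F6; iBu2AlH with ZnCl2 gives the opposite carbinol if that is the one needed. Thermal sulfoxide elimination (toluene, CaCO3, 110 °C) runs away from the carbinol and comes back to the route at 16.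

Further compounds
F1 | step 10 | diethyl 2-({[(1R)-2-[(2S)-5-{[tert-butyl(diphenyl)silyl]oxy}pentan-2-yl]-3-methylcyclohexa-2,5-dien-1-yl]oxy}methyl)propanedioate | CC1=C([C@@H](C)CCCO[Si](c2ccccc2)(c2ccccc2)C(C)(C)C)[C@H](OCC(C(=O)OCC)C(=O)OCC)C=CC1
F2 | step 12 | (3aS,4R,7aR)-4-hydroxy-6-methyl-3-[(phenylsulfanyl)methyl]-5-[(2S)-5-{[tert-butyl(diphenyl)silyl]oxy}pentan-2-yl]-3a,4,7,7a-tetrahydro-1-benzofuran-2(3H)-one, C3 epimers | C(Sc3ccccc3)C1C(=O)O[C@@H]2CC(C)=C([C@@H](C)CCCO[Si](c3ccccc3)(c3ccccc3)C(C)(C)C)[C@H](O)[C@H]12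
F3 | step 12 | (2R)-2-methylbutanoate of F2 | C(Sc3ccccc3)C1C(=O)O[C@@H]2CC(C)=C([C@@H](C)CCCO[Si](c3ccccc3)(c3ccccc3)C(C)(C)C)[C@H](OC(=O)[C@H](C)CC)[C@H]12
F4 | step 12 | sulfoxide of F3 | C(S(=O)c3ccccc3)C1C(=O)O[C@@H]2CC(C)=C([C@@H](C)CCCO[Si](c3ccccc3)(c3ccccc3)C(C)(C)C)[C@H](OC(=O)[C@H](C)CC)[C@H]12
F5 | step 7 | 3-methyl-6-[(R)-(4-methylphenyl)sulfinyl]-2-[(2S)-5-{[tert-butyl(diphenyl)silyl]oxy}pentan-2-yl]cyclohex-2-en-1-one, C6 epimers | CC1=C([C@@H](C)CCCO[Si](c2ccccc2)(c2ccccc2)C(C)(C)C)C(=O)C([S@@](=O)c2ccc(C)cc2)CC1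
F6 | step 7 | (1S)-3-methyl-6-[(R)-(4-methylphenyl)sulfinyl]-2-[(2S)-5-{[tert-butyl(diphenyl)silyl]oxy}pentan-2-yl]cyclohex-2-en-1-ol, C6 epimers | CC1=C([C@@H](C)CCCO[Si](c2ccccc2)(c2ccccc2)C(C)(C)C)[C@H](O)C([S@@](=O)c2ccc(C)cc2)CC1
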